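**Retrosynthetic overview**
1. Target ⇐ 4'-O-prenylation of 7-O-pivaloyl-tectorigenin, then ester methanolysis. The prenyl ether goes on last because it would not survive Tl(III), H2/Pd or acid.
2. Tectorigenin ⇐ its 5,7,4'-tri-O-benzyl ether ⇐ oxidative 1,2-aryl shift and acid ring closure of a 2'-hydroxychalcone. The pyranone ring is the only ring built; both benzene rings are bought in.
3. Chalcone ⇐ Claisen–Schmidt aldol condensation of an A-ring acetophenone with 4-(benzyloxy)benzaldehyde. This bond becomes C2–C3 of the isoflavone.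
4. Acetophenone ⇐ symmetric 3,5-bis(benzyloxy)-4-methoxyphenol by ortho-lithiation/acylation. The symmetry fixes 6-OMe rather than 8-OMe.
5. Phenol ⇐ methyl 3,5-dihydroxy-4-methoxybenzoate by benzylation, reduction, oxidation and Baeyer–Villiger oxidation.

Assumption: the target has no stereocentre, so no enantiocontrol is needed; the racemic centres in 13 and 18 are transient and are destroyed.

**Route**

Step 1
Reactants: 1 methyl 3,5-dihydroxy-4-methoxybenzoate; 2 benzyl bromide
Product: 3 methyl 3,5-bis(benzyloxy)-4-methoxybenzoate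
Conditions: BnBr, K2CO3, DMF, 60 °C
Reagents that add atoms: benzyl bromide BrCc1ccccc1
Why: Williamson ether synthesis on the two equivalent phenols; the methyl ester is untouched.

Step 2
Reactants: 3 methyl 3,5-bis(benzyloxy)-4-methoxybenzoate
Product: 4 [3,5-bis(benzyloxy)-4-methoxyphenyl]methanol
Conditions: LiAlH4, THF, 0 °C to rt
Reagents that add atoms: none
Why: Hydride reduction of the ester to the primary benzylic alcohol; aryl benzyl ethers are inert to LiAlH4.

Step 3
Reactants: 4 [3,5-bis(benzyloxy)-4-methoxyphenyl]methanol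
Product: 5 3,5-bis(benzyloxy)-4-methoxybenzaldehyde
Conditions: activated MnO2, CH2Cl2, rt
Reagents that add atoms: none
Why: Selective MnO2 oxidation of a benzylic alcohol stops cleanly at the aldehyde.

Step 4
Reactants: 5 3,5-bis(benzyloxy)-4-methoxybenzaldehyde; 6 3-chloroperoxybenzoic acid (mCPBA)
Product: 8 3,5-bis(benzyloxy)-4-methoxyphenol, via aryl formate 7 (not isolated)
Conditions: mCPBA, CH2Cl2, 0 °C to rt; aq. NaHCO3 wash; then K2CO3 (cat.), MeOH, rt
Reagents that add atoms: 3-chloroperoxybenzoic acid OOC(=O)c1cccc(Cl)c1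
Why: Baeyer–Villiger (Dakin-type) oxidation with migration of the electron-rich aryl group gives the formate, which is methanolysed to a phenol whose two free ring positions are equivalent.

Step 5
Reactants: 8 3,5-bis(benzyloxy)-4-methoxyphenol; 9 chloromethyl methyl ether
Product: 10 1,3-bis(benzyloxy)-2-methoxy-5-(methoxymethoxy)benzene
Conditions: MOMCl, K2CO3, acetone, rt
Reagents that add atoms: chloromethyl methyl ether COCCl
Why: O-alkylation of the unhindered phenoxide gives the MOM ether, a strong ortho-directing group for the next step.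

Step 6
Reactants: 10 1,3-bis(benzyloxy)-2-methoxy-5-(methoxymethoxy)benzene; 11 N-methoxy-N-methylacetamide
Product: 14 1-[2,4-bis(benzyloxy)-3-methoxy-6-(methoxymethoxy)phenyl]ethan-1-one, via aryllithium 12 (not isolated), via lithium hemiaminal 13 (not isolated)
Conditions: n-BuLi, THF, 0 °C; then MeC(O)N(OMe)Me, −78 °C to rt; H2O
Reagents that add atoms: N-methoxy-N-methylacetamide CC(=O)N(C)OC
Why: Directed ortho-metalation at the position flanked by OMOM and OBn (both such positions are equivalent), then Weinreb-amide acylation, whose stable chelated adduct prevents over-addition.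

Step 7
Reactants: 14 1-[2,4-bis(benzyloxy)-3-methoxy-6-(methoxymethoxy)phenyl]ethan-1-one
Product: 15 1-[2,4-bis(benzyloxy)-6-hydroxy-3-methoxyphenyl]ethan-1-one
Conditions: 3 M HCl, MeOH/THF, 50 °C
Reagents that add atoms: none
Why: Acid-catalysed acetal cleavage removes only the MOM group and frees the one phenol that will become O1; benzyl ethers survive dilute HCl.

Step 8
Reactants: 15 1-[2,4-bis(benzyloxy)-6-hydroxy-3-methoxyphenyl]ethan-1-one; 16 4-(benzyloxy)benzaldehyde
Product: 17 (E)-1-[2,4-bis(benzyloxy)-6-hydroxy-3-methoxyphenyl]-3-[4-(benzyloxy)phenyl]prop-2-en-1-one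
Conditions: KOH, EtOH/H2O, rt; then dil. HCl to pH 4
Reagents that add atoms: 4-(benzyloxy)benzaldehyde O=Cc1ccc(OCc2ccccc2)cc1
Why: Claisen–Schmidt crossed aldol condensation of the methyl ketone enolate with a non-enolisable aldehyde joins the A- and B-ring fragments; E1cB dehydration gives the thermodynamic E-enone.

Step 9
Reactants: 17 (E)-1-[2,4-bis(benzyloxy)-6-hydroxy-3-methoxyphenyl]-3-[4-(benzyloxy)phenyl]prop-2-en-1-one
Product: 19 5,7-bis(benzyloxy)-3-[4-(benzyloxy)phenyl]-6-methoxy-4H-chromen-4-one, via dimethyl acetal 18 (not isolated)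
Conditions: Tl(NO3)3·3H2O, MeOH/HC(OMe)3/CH2Cl2, rt; then 10% HCl, MeOH/THF, 60 °C
Reagents that add atoms: none
Why: Tl(III)-mediated oxidative 1,2-aryl migration of the chalcone gives the β-keto acetal (its methoxy groups come from solvent methanol), and acid closes the pyranone through the only free phenol, fixing 6-OMe.

Step 10
Reactants: 19 5,7-bis(benzyloxy)-3-[4-(benzyloxy)phenyl]-6-methoxy-4H-chromen-4-one
Product: 20 5,7-dihydroxy-3-(4-hydroxyphenyl)-6-methoxy-4H-chromen-4-one (tectorigenin)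
Conditions: H2 (1 atm), 10% Pd/C, THF/MeOH, rt
Reagents that add atoms: none
Why: Catalytic hydrogenolysis removes all three benzyl ethers; the reaction is stopped at full debenzylation, before the conjugated chromone C2=C3 bond is reduced.

Step 11
Reactants: 20 tectorigenin; 21 pivaloyl chloride
Product: 23 5-hydroxy-3-(4-hydroxyphenyl)-6-methoxy-4-oxo-4H-chromen-7-yl 2,2-dimethylpropanoate, via potassium 7-phenoxide 22 (not isolated)
Conditions: t-BuOK (1.0 equiv), DMF, 0 °C; then PivCl (1.0 equiv), 0 °C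
Reagents that add atoms: pivaloyl chloride CC(C)(C)C(Cl)=O
Why: The 7-OH is the most acidic phenol (vinylogous acid para to C4=O; the 5-OH is chelated), so one equivalent of base gives the 7-monoanion and O-acylation occurs there.

Step 12
Reactants: 23 7-O-pivaloyl-tectorigenin; 24 3-methylbut-2-en-1-ol
Product: 25 5-hydroxy-6-methoxy-3-{4-[(3-methylbut-2-en-1-yl)oxy]phenyl}-4-oxo-4H-chromen-7-yl 2,2-dimethylpropanoate
Conditions: prenol, PPh3, DIAD, THF, 0 °C to rt
Reagents that add atoms: 3-methylbut-2-en-1-ol CC(C)=CCO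
Why: Mitsunobu etherification of the only free non-chelated phenol with a primary allylic alcohol; no free phenoxide is present, so the pivalate does not migrate, and the H-bonded 5-OH is inert.

Step 13
Reactants: 25 7-O-pivaloyl derivative of the target
Product: 26 5,7-dihydroxy-6-methoxy-3-{4-[(3-methylbut-2-en-1-yl)oxy]phenyl}-4H-chromen-4-one
Conditions: K2CO3 (cat.), MeOH, rt; aq. NH4Cl work-up
Reagents that add atoms: none
Why: Base-catalysed transesterification cleaves the activated aryl pivalate; the acid-sensitive prenyl ether and the isoflavone core are stable to carbonate in methanol at rt.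

**Compound list**
1 | methyl 3,5-dihydroxy-4-methoxybenzoate | COC(=O)c1cc(O)c(OC)c(O)c1 | starting material
2 | benzyl bromide | BrCc1ccccc1 | starting material
3 | methyl 3,5-bis(benzyloxy)-4-methoxybenzoate | COC(=O)c1cc(OCc2ccccc2)c(OC)c(OCc2ccccc2)c1 | intermediate
4 | [3,5-bis(benzyloxy)-4-methoxyphenyl]methanol | OCc1cc(OCc2ccccc2)c(OC)c(OCc2ccccc2)c1 | intermediate
5 | 3,5-bis(benzyloxy)-4-methoxybenzaldehyde | O=Cc1cc(OCc2ccccc2)c(OC)c(OCc2ccccc2)c1 | intermediate
6 | 3-chloroperoxybenzoic acid | OOC(=O)c1cccc(Cl)c1 | starting material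
7 | 3,5-bis(benzyloxy)-4-methoxyphenyl formate | O=COc1cc(OCc2ccccc2)c(OC)c(OCc2ccccc2)c1 | intermediate (not isolated)
8 | 3,5-bis(benzyloxy)-4-methoxyphenol | Oc1cc(OCc2ccccc2)c(OC)c(OCc2ccccc2)c1 | intermediate
9 | chloromethyl methyl ether | COCCl | starting material
10 | 1,3-bis(benzyloxy)-2-methoxy-5-(methoxymethoxy)benzene | COCOc1cc(OCc2ccccc2)c(OC)c(OCc2ccccc2)c1 | intermediate
11 | N-methoxy-N-methylacetamide | CC(=O)N(C)OC | starting material
12 | [2,4-bis(benzyloxy)-3-methoxy-6-(methoxymethoxy)phenyl]lithium | [Li]c1c(OCOC)cc(OCc2ccccc2)c(OC)c1OCc1ccccc1 | intermediate (not isolated)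
13 | lithium 1-[2,4-bis(benzyloxy)-3-methoxy-6-(methoxymethoxy)phenyl]-1-[methoxy(methyl)amino]ethan-1-olate (racemic) | [Li]OC(C)(N(C)OC)c1c(OCOC)cc(OCc2ccccc2)c(OC)c1OCc1ccccc1 | intermediate (not isolated)
14 | 1-[2,4-bis(benzyloxy)-3-methoxy-6-(methoxymethoxy)phenyl]ethan-1-one | CC(=O)c1c(OCOC)cc(OCc2ccccc2)c(OC)c1OCc1ccccc1 | intermediate
15 | 1-[2,4-bis(benzyloxy)-6-hydroxy-3-methoxyphenyl]ethan-1-one | CC(=O)c1c(O)cc(OCc2ccccc2)c(OC)c1OCc1ccccc1 | intermediate
16 | 4-(benzyloxy)benzaldehyde | O=Cc1ccc(OCc2ccccc2)cc1 | starting material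
17 | (E)-1-[2,4-bis(benzyloxy)-6-hydroxy-3-methoxyphenyl]-3-[4-(benzyloxy)phenyl]prop-2-en-1-one | O=C(/C=C/c1ccc(OCc2ccccc2)cc1)c1c(O)cc(OCc2ccccc2)c(OC)c1OCc1ccccc1 | intermediate
18 | 1-[2,4-bis(benzyloxy)-6-hydroxy-3-methoxyphenyl]-2-[4-(benzyloxy)phenyl]-3,3-dimethoxypropan-1-one (racemic) | COC(OC)C(c1ccc(OCc2ccccc2)cc1)C(=O)c1c(O)cc(OCc2ccccc2)c(OC)c1OCc1ccccc1 | intermediate (not isolated)
19 | 5,7-bis(benzyloxy)-3-[4-(benzyloxy)phenyl]-6-methoxy-4H-chromen-4-one | COc1c(OCc2ccccc2)cc2occ(-c3ccc(OCc4ccccc4)cc3)c(=O)c2c1OCc1ccccc1 | intermediate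
20 | 5,7-dihydroxy-3-(4-hydroxyphenyl)-6-methoxy-4H-chromen-4-one (tectorigenin) | COc1c(O)cc2occ(-c3ccc(O)cc3)c(=O)c2c1O | intermediate
21 | pivaloyl chloride | CC(C)(C)C(Cl)=O | starting material
22 | potassium 5-hydroxy-3-(4-hydroxyphenyl)-6-methoxy-4-oxo-4H-chromen-7-olate | COc1c([O-])cc2occ(-c3ccc(O)cc3)c(=O)c2c1O.[K+] | intermediate (not isolated)
23 | 5-hydroxy-3-(4-hydroxyphenyl)-6-methoxy-4-oxo-4H-chromen-7-yl 2,2-dimethylpropanoate | COc1c(OC(=O)C(C)(C)C)cc2occ(-c3ccc(O)cc3)c(=O)c2c1O | intermediate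
24 | 3-methylbut-2-en-1-ol (prenol) | CC(C)=CCO | starting material
25 | 5-hydroxy-6-methoxy-3-{4-[(3-methylbut-2-en-1-yl)oxy]phenyl}-4-oxo-4H-chromen-7-yl 2,2-dimethylpropanoate | COc1c(OC(=O)C(C)(C)C)cc2occ(-c3ccc(OCC=C(C)C)cc3)c(=O)c2c1O | intermediate
26 | 5,7-dihydroxy-6-methoxy-3-{4-[(3-methylbut-2-en-1-yl)oxy]phenyl}-4H-chromen-4-one | COc1c(O)cc2occ(-c3ccc(OCC=C(C)C)cc3)c(=O)c2c1O | target

**Totals**
Total step count: 13. Longest linear sequence: 13 steps (1 to 26; aldehyde 16 is bought).

**Steps most likely to fail, with fallbacks**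

Step 6 is at risk because n-BuLi can also lithiate the benzylic CH2 of the benzyl ethers (Wittig rearrangement) instead of the ring. The fallback sets out from phenol 8 and avoids organolithium chemistry. Magnesium-mediated ortho-formylation (MgCl2, Et3N, paraformaldehyde, MeCN, reflux) gives 2,4-bis(benzyloxy)-6-hydroxy-3-methoxybenzaldehyde F1. Addition of MeMgBr (3 equiv, THF, 0 °C) gives racemic 1-[2,4-bis(benzyloxy)-6-hydroxy-3-methoxyphenyl]ethan-1-ol F2. MnO2 in CH2Cl2 oxidises this benzylic alcohol to the ketone, and the route is rejoined at 15.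

Step 9 is at risk because the Tl(III) rearrangement of a hindered, electron-rich 2'-hydroxychalcone can divert to aurone or over-oxidation products. The fallback sets out from chalcone 17 and goes through a flavanone instead. NaOAc in refluxing EtOH closes 17 by intramolecular oxa-Michael addition to racemic 5,7-bis(benzyloxy)-2-[4-(benzyloxy)phenyl]-6-methoxy-2,3-dihydro-4H-chromen-4-one F3. [Hydroxy(tosyloxy)iodo]benzene in refluxing MeCN then effects the oxidative 2,3-aryl migration, and the route is rejoined at 19.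

Step 11 is at risk because mono-acylation may not discriminate cleanly between 7-OH and 4'-OH. The fallback sets out from tectorigenin 20 and reverses the selectivity logic, with no protecting group. t-BuOK (2.1 equiv, DMF, 0 °C) gives the dipotassium 7,4'-bis(phenoxide) of tectorigenin F4. In this dianion the less delocalised 4'-phenoxide is the more nucleophilic site, so prenyl bromide (1.0 equiv) alkylates there. Mild acidic work-up gives the target directly, and the route is rejoined at 26.

**Further compounds**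
F1 | step 6 | 2,4-bis(benzyloxy)-6-hydroxy-3-methoxybenzaldehyde | O=Cc1c(O)cc(OCc2ccccc2)c(OC)c1OCc1ccccc1
F2 | step 6 | 1-[2,4-bis(benzyloxy)-6-hydroxy-3-methoxyphenyl]ethan-1-ol (racemic) | CC(O)c1c(O)cc(OCc2ccccc2)c(OC)c1OCc1ccccc1
F3 | step 9 | 5,7-bis(benzyloxy)-2-[4-(benzyloxy)phenyl]-6-methoxy-2,3-dihydro-4H-chromen-4-one (racemic) | COc1c(OCc2ccccc2)cc2OC(CC(=O)c2c1OCc1ccccc1)c1ccc(OCc2ccccc2)cc1
F4 | step 11 | dipotassium 5-hydroxy-6-methoxy-3-(4-oxidophenyl)-4-oxo-4H-chromen-7-olate | COc1c([O-])cc2occ(-c3ccc([O-])cc3)c(=O)c2c1O.[K+].[K+]
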